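## Retrosynthetic overview

1. The C11 methyl is added last by lactone enolate methylation; the bicyclo[2.2.2]oct-5-en-2-one comes from a pinacol-type 1,2-shift that expands the five-membered ring of a bridged bicyclo[3.2.1]oct-3-ene-1,2-diol.
2. That diol comes from a SmI2 ketone–enal coupling (C1–C2 bond); the diene side chain is put on C2′ beforehand by Pd-catalysed ketone α-alkenylation.
3. The cis-12,6-lactone comes from a 1,2-carbonyl transposition in ring B (Rubottom oxidation, Wittig, redox isomerisation) followed by hydride reduction.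
4. The angular (Z)-butenyl arm on C5 comes from a copper-catalysed conjugate addition to the (R)-Hajos–Parrish ketone, itself made from 2-methylcyclopentane-1,3-dione and methyl vinyl ketone.
5. Ring order: five-membered ring (starting material) → ring B (Robinson-type annulation) → lactone → bridging cyclohexene (pinacol coupling) → ring expansion to the bicyclo[2.2.2]octenone.

Assumption: C1–C12 follow eudesmane numbering of the lactone half and C1′/C2′ are the two bridge carbons from the diene unit; C6 in 12–14 and C2 in 27 are left undefined because both centres are erased later.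

## Route

Step 1
Reactants: 1 2-methylcyclopentane-1,3-dione; 2 but-3-en-2-one
Product: 3 2-methyl-2-(3-oxobutyl)cyclopentane-1,3-dione
Conditions: H2O, AcOH (cat.), 75 °C
Reagents that add atoms: none
Why: Michael addition of the acidic cyclic 1,3-dione to the enone gives the 2,2-disubstituted triketone without added base (no stereocentre formed).

Step 2
Reactants: 3 2-methyl-2-(3-oxobutyl)cyclopentane-1,3-dione
Product: 5 (R)-Hajos–Parrish ketone, via cis-ketol 4 (not isolated)
Conditions: (R)-proline (3 mol%), DMF, 20 °C; then H2SO4 (cat.), 95 °C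
Reagents that add atoms: none
Why: The Hajos–Parrish–Eder–Sauer–Wiechert proline-catalysed enamine aldol desymmetrises the dione, (R)-proline sets the angular C10 carbon as R, and acid dehydrates the ketol to the enone.

Step 3
Reactants: 6 but-2-yn-1-ol
Product: 8 (Z)-3-iodobut-2-en-1-ol, via sodium alkenylalanate 7 (not isolated)
Conditions: NaAlH2(OCH2CH2OCH3)2, THF, 0 to 20 °C; then I2, −78 to 0 °C
Reagents that add atoms: iodine II
Why: The propargylic aluminium alkoxide delivers hydride trans across the alkyne (trans-hydroalumination), so Al sits on C3 cis to the CH2O group and iodinolysis with retention gives the Z iodide.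

Step 4
Reactants: 8 (Z)-3-iodobut-2-en-1-ol
Product: 9 (Z)-triethyl[(3-iodobut-2-en-1-yl)oxy]silane
Conditions: Et3SiCl, imidazole, CH2Cl2, 0 °C
Reagents that add atoms: chlorotriethylsilane CC[Si](Cl)(CC)CC
Why: Standard silylation of the primary allylic alcohol; the triethylsilyl ether is later oxidised off directly in step 13.

Step 5
Reactants: 9 (Z)-triethyl[(3-iodobut-2-en-1-yl)oxy]silane; 5 (R)-Hajos–Parrish ketone
Product: 11 cis-hydrindanone C7 trimethylsilyl enol ether, via alkenylmagnesium chloride 10 (not isolated)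
Conditions: 9, i-PrMgCl·LiCl, THF, 20 °C; then 5, CuBr·SMe2 (20 mol%), Me3SiCl, HMPA, THF, −78 to −40 °C
Reagents that add atoms: chlorotrimethylsilane C[Si](C)(C)Cl
Why: Iodine–magnesium exchange keeps the alkene geometry, and the copper-catalysed, Me3SiCl/HMPA-accelerated conjugate addition (Nakamura–Kuwajima conditions) attacks C5 on the face of the C10 methyl to give the cis-hydrindane (sets C5) while trapping the C6=C7 enolate regiospecifically; the neopentyl C1 ketone is expected to survive slow Grignard addition at −78 °C.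

Step 6
Reactants: 11 cis-hydrindanone C7 trimethylsilyl enol ether
Product: 13 C6-hydroxy C7-ketone, via silyloxy epoxide 12 (not isolated)
Conditions: dimethyldioxirane (1.05 equiv), acetone/CH2Cl2, −78 °C; then K2CO3 (cat.), MeOH, 0 °C
Reagents that add atoms: dimethyldioxirane CC1(C)OO1
Why: Rubottom oxidation: the electron-rich silyl enol ether is epoxidised far faster than the hindered trisubstituted alkene, and methanolysis of the silyloxy epoxide gives the α-hydroxy ketone (the C6 configuration is erased in step 7).

Step 7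
Reactants: 13 C6-hydroxy C7-ketone
Product: 15 C6-keto C7-acetate methyl ester, via γ-hydroxy enoate 14 (not isolated)
Conditions: Ph3P=CHCO2Me, toluene, 90 °C; then DBU, MeOH, 40 °C
Reagents that add atoms: methyl (triphenylphosphoranylidene)acetate COC(=O)C=P(c1ccccc1)(c1ccccc1)c1ccccc1
Why: Wittig olefination of the activated α-hydroxy ketone, then base-mediated 1,3-proton shift of the γ-hydroxy enoate (redox isomerisation; any butenolide from the Z isomer is opened by methanol through its β,γ-isomer), transposes the carbonyl to C6 and lets C7 settle with the acetate arm equatorial (7S).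

Step 8
Reactants: 15 C6-keto C7-acetate methyl ester
Product: 17 cis-lactone C1-alcohol, via dihydroxy ester 16 (not isolated)
Conditions: NaBH4, MeOH/THF, −20 to 20 °C
Reagents that add atoms: none
Why: Borohydride should reach the C6 ketone from the face of the five-membered ring, because the other face carries the axial C10 methyl and the angular alkenyl group, so the 6β-alkoxide forms cis to the C7 arm and lactonises (sets C6 as R); the C1 ketone is also reduced and is restored in step 9.

Step 9
Reactants: 17 cis-lactone C1-alcohol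
Product: 18 keto lactone
Conditions: Dess–Martin periodinane, CH2Cl2, 20 °C
Reagents that add atoms: none
Why: Dess–Martin oxidation of the only free alcohol regenerates the C1 ketone without touching the lactone or the silyl ether.

Step 10
Reactants: 19 5-bromo-2-methylpent-2-ene
Product: 20 6-methylhept-5-en-1-yne
Conditions: LiC≡CH·H2NCH2CH2NH2, DMSO, 10 to 20 °C
Reagents that add atoms: lithium acetylide–ethylenediamine [Li]C#C.NCCN
Why: SN2 alkylation of lithium acetylide by the primary bromide in DMSO.

Step 11
Reactants: 20 6-methylhept-5-en-1-yne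
Product: 22 2-bromo-6-methylhepta-1,5-diene, via bromoalkenylborane 21 (not isolated)
Conditions: B-bromo-9-borabicyclo[3.3.1]nonane, CH2Cl2, 0 °C; then AcOH, 0 °C
Reagents that add atoms: B-bromo-9-borabicyclo[3.3.1]nonane BrB1C2CCCC1CCC2
Why: Hara–Suzuki syn-bromoboration of the terminal alkyne followed by protonolysis is a Markovnikov HBr addition that leaves the trisubstituted alkene untouched.

Step 12
Reactants: 18 keto lactone; 22 2-bromo-6-methylhepta-1,5-diene
Product: 24 C2′-alkenylated keto lactone, via lithium enolate 23 (not isolated)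
Conditions: LiN(SiMe3)2 (1.05 equiv), toluene, −78 °C; then 22, Pd2(dba)3 (2.5 mol%), P(t-Bu)3 (6 mol%), 20 °C
Reagents that add atoms: none
Why: Palladium-catalysed α-alkenylation of the ketone enolate (Buchwald–Hartwig-type enolate coupling); C1 can enolise only toward C2′, and the C–C bond should form on the face opposite the angular methyl and alkenyl groups, which is also judged the thermodynamic epimer, setting C2′.

Step 13
Reactants: 24 C2′-alkenylated keto lactone
Product: 26 keto (Z)-enal, via alkoxysulfonium chloride 25 (not isolated)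
Conditions: (COCl)2, DMSO, CH2Cl2, −78 to −40 °C; then Et3N, −78 to 0 °C
Reagents that add atoms: none
Why: Swern oxidation acts directly on the primary triethylsilyl ether (silyl transfer to chloride, then alkoxysulfonium fragmentation), giving the (Z)-enal in one operation.

Step 14
Reactants: 26 keto (Z)-enal
Product: 27 bridged bicyclo[3.2.1]oct-3-ene-1,2-diol
Conditions: SmI2 (2.5 equiv), t-BuOH (2 equiv), THF, −78 °C
Reagents that add atoms: none
Why: SmI2 ketone–aldehyde pinacol (ketyl) coupling closes the six-membered ring; the tether on C5 forces the new C1–C2 bond onto the face of the C10 methyl, so the C1 hydroxyl ends cis to the C2′ side chain, and the C2 configuration does not matter.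

Step 15
Reactants: 27 bridged bicyclo[3.2.1]oct-3-ene-1,2-diol
Product: 28 11-nor-methyl target
Conditions: (PhO)2P(O)OH (10 mol%), (CF3)2CHOH/CH2Cl2 (1:4), −20 °C
Reagents that add atoms: none
Why: Proposed new method: mild Brønsted acid in (CF3)2CHOH ionises only the secondary allylic C2 hydroxyl (the C1 hydroxyl is at a bridgehead and cannot ionise) to a C2–C3–C4 allyl cation; by a rough geometric estimate the C1–C2′ bond of the two-carbon bridge lies about 20° from the empty p axis at C2 and the C1–C10 bond about 55°, so C2′ should migrate with retention while the C1 hydroxyl becomes the ketone, which expands the five-membered ring into the bicyclo[2.2.2]oct-5-en-2-one, sets C2 and leaves the C3=C4 alkene; the closest known reactions are pinacol/semipinacol shifts of allylic 1,2-diols and the bicyclo[3.2.1]octyl–bicyclo[2.2.2]octyl cation interconversion, which has not been used in this direction on a bridgehead diol.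

Step 16
Reactants: 28 11-nor-methyl target
Product: 30 target CNP0385704.2, via lithium lactone enolate 29 (not isolated)
Conditions: LiN(i-Pr)2, THF, −78 °C; then MeI, −78 to −40 °C
Reagents that add atoms: iodomethane CI
Why: Enolate alkylation of the cis-fused γ-lactone occurs from the convex face (that of H6 and H7), setting C11 as S; the C1 ketone has no enolisable α-hydrogen (bridgehead C2, quaternary C10).

## Compound list

1 | 2-methylcyclopentane-1,3-dione | CC1C(=O)CCC1=O | starting material
2 | but-3-en-2-one (methyl vinyl ketone) | CC(=O)C=C | starting material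
3 | 2-methyl-2-(3-oxobutyl)cyclopentane-1,3-dione | CC(=O)CCC1(C)C(=O)CCC1=O | intermediate
4 | (3aR,7aR)-3a-hydroxy-7a-methylhexahydro-1H-indene-1,5(4H)-dione (cis-ketol) | C[C@@]12CCC(=O)C[C@]1(O)CCC2=O | intermediate
5 | (7aR)-7a-methyl-2,3,7,7a-tetrahydro-1H-indene-1,5(6H)-dione ((R)-Hajos–Parrish ketone) | C[C@@]12CCC(=O)C=C1CCC2=O | intermediate
6 | but-2-yn-1-ol | CC#CCO | starting material
7 | sodium cyclic alkenyl(alkoxy)bis(2-methoxyethoxy)alanate | [Na+].CC1=CCO[Al-]1(OCCOC)OCCOC | intermediate
8 | (Z)-3-iodobut-2-en-1-ol | C/C(I)=C/CO | intermediate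
9 | (Z)-triethyl[(3-iodobut-2-en-1-yl)oxy]silane | C/C(I)=C/CO[Si](CC)(CC)CC | intermediate
10 | (Z)-[4-(triethylsilyloxy)but-2-en-2-yl]magnesium chloride | C/C([Mg]Cl)=C/CO[Si](CC)(CC)CC | intermediate
11 | cis-hydrindan-1-one with C7 trimethylsilyl enol ether (C6=C7) and angular (Z)-4-(triethylsilyloxy)but-2-en-2-yl on C5, cis to the C10 methyl | C[C@@]12CCC(O[Si](C)(C)C)=C[C@]1(/C(C)=C\CO[Si](CC)(CC)CC)CCC2=O | intermediate
12 | C6–C7 epoxide of 11 (silyloxy epoxide, epoxide face undefined) | C[C@@]12CCC3(O[Si](C)(C)C)OC3[C@]1(/C(C)=C\CO[Si](CC)(CC)CC)CCC2=O | intermediate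
13 | cis-hydrindane-1,7-dione with C6 hydroxyl (C6 undefined) and the angular silyloxybutenyl arm | C[C@@]12CCC(=O)C(O)[C@]1(/C(C)=C\CO[Si](CC)(CC)CC)CCC2=O | intermediate
14 | C7 (methoxycarbonyl)methylidene C6 alcohol (alkene geometry and C6 undefined) | C[C@@]12CCC(=CC(=O)OC)C(O)[C@]1(/C(C)=C\CO[Si](CC)(CC)CC)CCC2=O | intermediate
15 | cis-hydrindane-1,6-dione with (7S) equatorial CH2CO2Me on C7 | C[C@@]12CC[C@@H](CC(=O)OC)C(=O)[C@]1(/C(C)=C\CO[Si](CC)(CC)CC)CCC2=O | intermediate
16 | 1β,6β-diol methyl ester (both hydroxyls on the face of the C10 methyl) | C[C@@]12CC[C@@H](CC(=O)OC)[C@@H](O)[C@]1(/C(C)=C\CO[Si](CC)(CC)CC)CC[C@H]2O | intermediate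
17 | cis-fused 12,6-lactone (6R,7S) with C1 β-alcohol | C[C@@]12CC[C@H]3CC(=O)O[C@H]3[C@]1(/C(C)=C\CO[Si](CC)(CC)CC)CC[C@H]2O | intermediate
18 | cis-fused 12,6-lactone with C1 ketone (keto lactone) | C[C@@]12CC[C@H]3CC(=O)O[C@H]3[C@]1(/C(C)=C\CO[Si](CC)(CC)CC)CCC2=O | intermediate
19 | 5-bromo-2-methylpent-2-ene | CC(C)=CCCBr | starting material
20 | 6-methylhept-5-en-1-yne | CC(C)=CCCC#C | intermediate
21 | (Z)-B-(2-bromo-6-methylhepta-1,5-dien-1-yl)-9-borabicyclo[3.3.1]nonane | CC(C)=CCC/C(Br)=C/B1C2CCCC1CCC2 | intermediate
22 | 2-bromo-6-methylhepta-1,5-diene | CC(C)=CCCC(Br)=C | intermediate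
23 | lithium C1=C2′ enolate of 18 | C[C@@]12CC[C@H]3CC(=O)O[C@H]3[C@]1(/C(C)=C\CO[Si](CC)(CC)CC)CC=C2O[Li] | intermediate
24 | keto lactone with 6-methylhepta-1,5-dien-2-yl on C2′, trans to the C10 methyl | C[C@@]12CC[C@H]3CC(=O)O[C@H]3[C@]1(/C(C)=C\CO[Si](CC)(CC)CC)C[C@H](C(=C)CCC=C(C)C)C2=O | intermediate
25 | dimethyl(alkoxy)sulfonium chloride of the allylic alcohol of 24 | C[C@@]12CC[C@H]3CC(=O)O[C@H]3[C@]1(/C(C)=C\CO[S+](C)C)C[C@H](C(=C)CCC=C(C)C)C2=O.[Cl-] | intermediate
26 | keto lactone with angular (Z)-4-oxobut-2-en-2-yl arm on C5 (keto enal) | C[C@@]12CC[C@H]3CC(=O)O[C@H]3[C@]1(/C(C)=C\C=O)C[C@H](C(=C)CCC=C(C)C)C2=O | intermediate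
27 | bridged diol: C1 (bridgehead) and C2 hydroxyls, C3=C4 alkene, C1 hydroxyl cis to the C2′ side chain, C2 undefined | C[C@@]12CC[C@H]3CC(=O)O[C@H]3[C@@]14C(C)=CC(O)[C@]2(O)[C@@H](C(=C)CCC=C(C)C)C4 | intermediate
28 | 11-nor-methyl target (CH2 at C11) | C=C(CCC=C(C)C)[C@H]1C[C@]23C(C)=C[C@H]1C(=O)[C@]2(C)CC[C@H]1CC(=O)O[C@H]13 | intermediate
29 | lithium lactone enolate of 28 | C=C(CCC=C(C)C)[C@H]1C[C@]23C(C)=C[C@H]1C(=O)[C@]2(C)CC[C@H]1C=C(O[Li])O[C@H]13 | intermediate
30 | CNP0385704.2 (C2′ S, C2 R, C5 S, C6 R, C7 S, C10 R, C11 S) | C=C(CCC=C(C)C)[C@H]1C[C@]23C(C)=C[C@H]1C(=O)[C@]2(C)CC[C@H]1[C@H](C)C(=O)O[C@H]13 | target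

## Step count and risks

Total steps: 16 (12 in the main line, 2 for iodide 9, 2 for bromide 22). Longest linear sequence: 12 steps (1, 2, 5, 6, 7, 8, 9, 12, 13, 14, 15, 16).

Three steps most likely to fail:

Step 5 builds two adjacent quaternary carbons with an α-branched alkenyl nucleophile next to a free ketone. The fallback sets out from 5 and 9 and avoids the organomagnesium reagent: a nickel-catalysed reductive conjugate alkenylation (cross-electrophile coupling with NiCl2(dme), 2,9-dimethyl-1,10-phenanthroline, Mn powder and Et3SiCl in DMF) joins the two directly and gives the triethylsilyl enol ether F1, which under the conditions of step 6 comes back to the route at 13.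

Step 14 must couple a hindered ketone with a conjugated aldehyde on the crowded face. The fallback sets out from 26 and swaps reductive coupling for umpolung: an N-heterocyclic carbene (from 2-mesityl-6,7-dihydro-5H-pyrrolo[2,1-c][1,2,4]triazol-2-ium chloride and DBU, THF) adds the aldehyde carbon to the C1 ketone in a crossed benzoin reaction to give the bridged α-ketol F2, and Luche reduction (NaBH4, CeCl3·7H2O, MeOH, −78 °C) of its C2 ketone comes back to the route at 27.

Step 15 is the proposed new rearrangement; the one-carbon bridge (C10) could migrate instead, or the allyl cation could be trapped. The fallback sets out from 27 and uses the known stoichiometric semipinacol of a β-sulfonyloxy alcohol (Tsuchihashi–Suzuki): MsCl and Et3N (CH2Cl2, −40 °C) give the C2 methanesulfonate F3, and Et3Al (CH2Cl2, −78 °C) promotes the 1,2-shift of C2′, coming back to the route at 28.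

## Further compounds

F1 | step 5 | triethylsilyl enol ether analogue of 11 | C[C@@]12CCC(O[Si](CC)(CC)CC)=C[C@]1(/C(C)=C\CO[Si](CC)(CC)CC)CCC2=O
F2 | step 14 | bridged α-ketol (C1 hydroxyl, C2 ketone) | C[C@@]12CC[C@H]3CC(=O)O[C@H]3[C@@]14C(C)=CC(=O)[C@]2(O)[C@@H](C(=C)CCC=C(C)C)C4
F3 | step 15 | C2 methanesulfonate of 27 | C[C@@]12CC[C@H]3CC(=O)O[C@H]3[C@@]14C(C)=CC(OS(C)(=O)=O)[C@]2(O)[C@@H](C(=C)CCC=C(C)C)C4
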